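**Retrosynthetic overview**

1. Numbering: seven-membered ring C1 (O-angelate), C2 (O-2-methylbutanoate), C3 (OH), C4 (quaternary, CH3), C5, C6, C11 (CMe2); cyclobutane C4–C5–C6–C7; bridge C7–C8(=O)–C9–C10(CH3)–C5. The route rests on this feature: with C6 as a carbonyl, the four-membered ring is a 3,3-disubstituted cyclobutanone whose α-carbons C5 and C7 are spanned by C10–C9–C8 (a bicyclo[3.1.1]heptane-2,6-dione).
2. Key disconnection: C5–C10 and C7–C8, formed in one operation from a chiral enamine of prochiral 3-(PMB-oxymethyl)-3-methylcyclobutanone and (E)-crotonoyl chloride.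
3. Ring order: cyclobutane (dichloroketene [2+2]), then the six-membered bridge (key annulation), then the seven-membered ring (C11→C6 aldol of a (Z)-enone built on the C3 arm, with C8 masked as a TIPS enol ether), then bridgehead deoxygenation at C6.
4. End game: CBS reduction at C1, dihydroxylation of C2=C3 anti to C1–OH, C2/C3 acetonide, angelate at C1, (R)-2-methylbutanoate at C2.

Key step: step 5

Assumption: enamine 8 is an equilibrating pair of double-bond isomers (toward C5 or C7); the isomer that reacts is drawn.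
Assumption: in the CBS reduction (step 14) the fully substituted C11 side of the C1 ketone acts as the large group; the C8 epimer question does not arise because C8 stays sp2 throughout.

**Route**

Step 1
Reactants: 1 2-methylprop-2-en-1-ol
Product: 2 methallyl 4-methoxybenzyl ether
Conditions: NaH, PMBCl, TBAI (cat.), THF/DMF, 0 °C → rt
Reagents that add atoms: 4-methoxybenzyl chloride, COc1ccc(CCl)cc1
Why: Williamson etherification of a primary allylic alkoxide with a benzylic chloride; no stereocentre is involved.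

Step 2
Reactants: 2 methallyl 4-methoxybenzyl ether; 3 trichloroacetyl chloride
Product: 5 2,2-dichloro-3-[(4-methoxybenzyloxy)methyl]-3-methylcyclobutanone (racemic), via dichloroketene 4 (not isolated)
Conditions: Zn–Cu couple, POCl3, Et2O, reflux
Reagents that add atoms: trichloroacetyl chloride (3), ClC(=O)C(Cl)(Cl)Cl
Why: Ketene–alkene [2+2] cycloaddition of dichloroketene (made by zinc dechlorination) to a 1,1-disubstituted alkene, the ketene carbonyl carbon bonding to the CH2 terminus; the stereocentre formed is erased in step 3.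

Step 3
Reactants: 5 2,2-dichloro-3-[(4-methoxybenzyloxy)methyl]-3-methylcyclobutanone
Product: 6 3-[(4-methoxybenzyloxy)methyl]-3-methylcyclobutanone (prochiral)
Conditions: Zn dust, AcOH, rt
Reagents that add atoms: none
Why: Zinc reductive dechlorination of an α,α-dichloroketone gives the Cs-symmetric cyclobutanone with two enantiotopic α-CH2 groups.

Step 4
Reactants: 6 3-[(4-methoxybenzyloxy)methyl]-3-methylcyclobutanone; 7 (2R,5R)-2,5-dimethylpyrrolidine
Product: 8 (2R,5R)-1-{3-[(4-methoxybenzyloxy)methyl]-3-methylcyclobut-1-en-1-yl}-2,5-dimethylpyrrolidine (enamine)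
Conditions: TiCl4 (0.6 equiv), Et3N, toluene, 0 °C → rt; filtered under Ar and used crude
Reagents that add atoms: (2R,5R)-2,5-dimethylpyrrolidine (7), C[C@@H]1CC[C@@H](C)N1
Why: Titanium tetrachloride-mediated enamine condensation, which should work here because the small C=C–C angles of the cyclobutene relieve allylic strain with the 2,5-dimethyl groups; no permanent stereocentre is set.

Step 5
Reactants: 8 enamine; 9 (E)-but-2-enoyl chloride
Product: 13 7-[(4-methoxybenzyloxy)methyl]-4,7-dimethylbicyclo[3.1.1]heptane-2,6-dione (C6 and C8 ketones; three-carbon bridge cis to the C4 methyl; C10 methyl on the C6 side), via N-crotonoyl enammonium chloride 10 (not isolated), via ketene iminium chloride 11 (not isolated), via bicyclic keto iminium chloride 12 (not isolated)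
Conditions: toluene, 0 °C → 80 °C; then H2O (pH 5 acetate buffer)/THF, 0 °C
Reagents that add atoms: (E)-but-2-enoyl chloride (9), C/C=C/C(=O)Cl; water, O
Why: Proposed new method: N-acylation of 8 should give enammonium 10, whose 3-aza-Cope ([3,3]) shift through a chair joins C5 to C10 and leaves ketene–iminium 11; proton transfer then regenerates the enamine toward C7, which is C-acylated at C8 to give iminium 12, hydrolysed to 13. The closest known reaction is the α,α′-annulation of cyclohexanone and cyclopentanone enamines with acryloyl or crotonoyl chloride to bridged bicyclic diketones, which has not been shown for a cyclobutanone or with a chiral amine. The six-membered ring C5–C6–C7–C8–C9–C10 closes by 6-(enolendo)-exo-trig C-acylation (exo-dig if the ketene itself is attacked), and the irreversible acylation pays for the bicyclo[3.1.1] strain. C5 and C7, and with them the sense at C4, are set jointly: the C2-symmetric amine blocks one face of the enamine carbon with the methyl on its neighbouring ring carbon, whatever the N–C6 rotamer, so only "C5 from the face of the C4 methyl" or "C7 from the face of the ether arm" are open, and the substrate prefers the face anti to CH2OPMB, which would otherwise have to sit under the new bridge. C10 follows from the chair with the (E)-crotonyl methyl equatorial, and the configuration at C7 is forced by the tether. The step needs the methyl/arm facial choice, which with this amine leads to a separable diastereomer and not to the enantiomer when it fails, and it must avoid retro-Claisen opening of the 2-acylcyclobutanone, hence the cold, weakly acidic hydrolysis.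

Step 6
Reactants: 13 PMB-protected bicyclic dione
Product: 14 7-(hydroxymethyl)-4,7-dimethylbicyclo[3.1.1]heptane-2,6-dione
Conditions: DDQ, CH2Cl2/pH 7 buffer, 0 °C
Reagents that add atoms: none
Why: Oxidative PMB ether cleavage by benzylic hydride abstraction, under neutral conditions that should spare the non-enolisable β-diketone; no stereocentre is touched.

Step 7
Reactants: 14 hydroxymethyl dione
Product: 15 4,7-dimethyl-2,6-dioxobicyclo[3.1.1]heptane-7-carbaldehyde (C3 aldehyde)
Conditions: Dess–Martin periodinane, CH2Cl2, 0 °C → rt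
Reagents that add atoms: none
Why: Dess–Martin oxidation of a neopentyl primary alcohol to an aldehyde that has no α-hydrogen and therefore cannot epimerise or enolise.

Step 8
Reactants: 15 aldehyde dione
Product: 16 4,7-dimethyl-6-oxo-2-[(triisopropylsilyl)oxy]bicyclo[3.1.1]hept-2-ene-7-carbaldehyde (C8 TIPS enol ether; C6 ketone free)
Conditions: TIPSOTf, Et3N, CH2Cl2, −78 → 0 °C
Reagents that add atoms: triisopropylsilyl trifluoromethanesulfonate, CC(C)[Si](C(C)C)(C(C)C)OS(=O)(=O)C(F)(F)F
Why: Soft enolisation and O-silylation, regiodefined because C9 is the only enolisable position (C5 and C7 are bridgeheads, the aldehyde has no α-H); it removes the β-dicarbonyl relationship so that a later C6 alkoxide cannot fragment toward C8.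

Step 9
Reactants: 16 enol ether aldehyde
Product: 17 7-ethynyl-4,7-dimethyl-2-[(triisopropylsilyl)oxy]bicyclo[3.1.1]hept-2-en-6-one
Conditions: Ohira–Bestmann reagent, K2CO3, MeOH, 0 °C → rt
Reagents that add atoms: dimethyl (1-diazo-2-oxopropyl)phosphonate, COP(=O)(OC)C(=[N+]=[N-])C(C)=O
Why: Seyferth–Gilbert homologation (Ohira–Bestmann variant), in which the aldehyde reacts far faster than the hindered, non-enolisable cyclobutanone and the TIPS enol ether tolerates carbonate in methanol; it installs C2.

Step 10
Reactants: 17 terminal alkyne; 18 2-methylpropanoyl chloride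
Product: 19 4,7-dimethyl-7-(4-methyl-3-oxopent-1-yn-1-yl)-2-[(triisopropylsilyl)oxy]bicyclo[3.1.1]hept-2-en-6-one (ynone)
Conditions: PdCl2(PPh3)2 (cat.), CuI (cat.), Et3N, THF, rt
Reagents that add atoms: 2-methylpropanoyl chloride (18), CC(C)C(=O)Cl
Why: Acyl Sonogashira coupling, chosen because the copper acetylide does not add to the free C6 ketone; it installs C1 and C11 with its two methyls.

Step 11
Reactants: 19 ynone
Product: 20 4,7-dimethyl-7-[(Z)-4-methyl-3-oxopent-1-en-1-yl]-2-[(triisopropylsilyl)oxy]bicyclo[3.1.1]hept-2-en-6-one ((Z)-enone)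
Conditions: H2 (1 atm), Lindlar catalyst, quinoline, EtOAc, rt; used at once
Reagents that add atoms: none
Why: Lindlar semihydrogenation adds H2 syn to the alkyne and so gives the (Z)-C2=C3 enone needed for C11 to reach C6, leaving the enol ether and ketones untouched.

Step 12
Reactants: 20 (Z)-enone
Product: 23 tricyclic enone C6 methyl oxalate (C1 ketone; C2=C3; C6–O on the face of the C8–C10 bridge; C8 TIPS enol ether), via lithium dienolate 21 (not isolated), via lithium aldolate 22 (not isolated)
Conditions: LiHMDS, THF, −78 °C; then ClC(O)CO2Me, −78 → −20 °C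
Reagents that add atoms: methyl chlorooxoacetate, COC(=O)C(=O)Cl
Why: Intramolecular aldol addition, 7-(enolendo)-exo-trig, of the only possible enolate (C11) to the strained C6 ketone, where the tether from C4 lets C11 reach C6 only from the face opposite the C8–C10 bridge and so fixes C6; the aldolate is acylated in the flask before it can revert.

Step 13
Reactants: 23 C6 methyl oxalate
Product: 24 tricyclic enone with C6–H (C1 ketone; C2=C3; C8 TIPS enol ether)
Conditions: Bu3SnH, AIBN, toluene, 110 °C
Reagents that add atoms: none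
Why: Radical deoxygenation of a tertiary methyl oxalate with tributyltin hydride (Barton-type), where elimination is impossible and the caged bridgehead C6 radical can accept hydrogen only with retention; an acyl shift to C1 is geometrically excluded.

Step 14
Reactants: 24 tricyclic enone
Product: 25 C1 allylic alcohol (C1–OH on the C5 side of the seven-membered ring; C8 TIPS enol ether)
Conditions: (S)-2-methyl-CBS-oxazaborolidine, catecholborane, toluene, −78 °C
Reagents that add atoms: none
Why: Corey–Bakshi–Shibata 1,2-reduction, with the catalyst delivering hydride to the C1 carbonyl face on the C7 side (C11 as large group) and so setting C1, for which the nearly symmetric cage offers no reliable substrate bias.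

Step 15
Reactants: 25 C1 allylic alcohol TIPS enol ether
Product: 26 C1 allylic alcohol C8 ketone
Conditions: TBAF, AcOH, THF, 0 °C
Reagents that add atoms: none
Why: Buffered fluoride cleavage of the silyl enol ether regenerates the C8 ketone by protonation at the non-stereogenic C9, safe now that C6 carries no oxygen.

Step 16
Reactants: 26 C1 allylic alcohol C8 ketone
Product: 27 C1,C2,C3-triol C8 ketone (C2–OH and C3–OH on the C7 side; C1–OH on the C5 side)
Conditions: OsO4 (cat.), NMO, acetone/H2O, rt
Reagents that add atoms: osmium tetroxide (catalytic), O=[Os](=O)(=O)=O; N-methylmorpholine N-oxide, C[N+]1([O-])CCOCC1; water, O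
Why: Upjohn dihydroxylation adds syn to the C2=C3 face anti to the allylic C1 hydroxyl (Kishi's rule), setting C2 and C3 cis to each other and trans to C1–O.

Step 17
Reactants: 27 triol
Product: 28 C2,C3-acetonide with free C1–OH
Conditions: 2,2-dimethoxypropane, PPTS (cat.), acetone, rt
Reagents that add atoms: 2,2-dimethoxypropane, COC(C)(C)OC
Why: Acid-catalysed acetonide formation under thermodynamic control picks the cis C2/C3 diol over the trans C1/C2 pair, leaving C1–OH as the only free hydroxyl.

Step 18
Reactants: 28 acetonide alcohol; 29 angelic acid [(Z)-2-methylbut-2-enoic acid]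
Product: 31 C1 angelate C2,C3-acetonide, via angelic 2,4,6-trichlorobenzoic anhydride 30 (not isolated)
Conditions: 2,4,6-trichlorobenzoyl chloride, Et3N, toluene, rt; then 28, 80 °C (no DMAP)
Reagents that add atoms: angelic acid (29), C/C=C(/C)C(=O)O
Why: Yamaguchi mixed-anhydride esterification run without a nucleophilic catalyst, the conditions under which angelates are formed without Z→E isomerisation to the tiglate; C1 is not affected.

Step 19
Reactants: 31 C1 angelate acetonide
Product: 32 C1 angelate C2,C3-diol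
Conditions: TFA/H2O (9:1), CH2Cl2, 0 °C
Reagents that add atoms: none
Why: Acid hydrolysis of the cyclic ketal, kept cold and brief so that neither angelate isomerisation nor C1→C2 acyl migration should compete.

Step 20
Reactants: 32 C1 angelate diol; 33 (R)-2-methylbutanoic acid
Product: 35 CNP0206299.1 (target), via (R)-2-methylbutanoic 2,4,6-trichlorobenzoic anhydride 34 (not isolated)
Conditions: 2,4,6-trichlorobenzoyl chloride, Et3N, THF, rt; then 32, DMAP, toluene, 0 °C
Reagents that add atoms: (R)-2-methylbutanoic acid (33), CC[C@@H](C)C(=O)O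
Why: Yamaguchi esterification, selective for C2–OH because C3–OH is neopentyl (next to quaternary C4) and a C3 ester would be the less stable regioisomer; the acid stereocentre is carried in unchanged.

**Compound list**

1 | 2-methylprop-2-en-1-ol | CC(=C)CO | starting material
2 | 1-methoxy-4-{[(2-methylprop-2-en-1-yl)oxy]methyl}benzene | COc1ccc(COCC(C)=C)cc1 | intermediate
3 | trichloroacetyl chloride | ClC(=O)C(Cl)(Cl)Cl | starting material
4 | dichloroketene | ClC(Cl)=C=O | intermediate
5 | 2,2-dichloro-3-[(4-methoxybenzyloxy)methyl]-3-methylcyclobutanone (racemic) | COc1ccc(COCC2(C)CC(=O)C2(Cl)Cl)cc1 | intermediate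
6 | 3-[(4-methoxybenzyloxy)methyl]-3-methylcyclobutanone | COc1ccc(COCC2(C)CC(=O)C2)cc1 | intermediate
7 | (2R,5R)-2,5-dimethylpyrrolidine | C[C@@H]1CC[C@@H](C)N1 | starting material
8 | (2R,5R)-1-{3-[(4-methoxybenzyloxy)methyl]-3-methylcyclobut-1-en-1-yl}-2,5-dimethylpyrrolidine (drawn as the C5=C6 isomer) | C[C@@H]1CC[C@@H](C)N1C2=C[C@@](C)(COCc3ccc(OC)cc3)C2 | intermediate
9 | (E)-but-2-enoyl chloride | C/C=C/C(=O)Cl | starting material
10 | N-crotonoyl-N-(cyclobutenyl)-2,5-dimethylpyrrolidinium chloride | C/C=C/C(=O)[N+]1(C2=C[C@@](C)(COCc3ccc(OC)cc3)C2)[C@H](C)CC[C@H]1C.[Cl-] | intermediate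
11 | cyclobutylidene pyrrolidinium chloride carrying the C10(CH3)–C9H=C8=O ketene chain on C5 | COc1ccc(COC[C@]2(C)[C@@H]([C@H](C)C=C=O)C(=[N+]3[C@H](C)CC[C@H]3C)C2)cc1.[Cl-] | intermediate
12 | C6 iminium chloride of the bicyclo[3.1.1]heptane-2,6-dione (C8 ketone) | COc1ccc(COC[C@]2(C)[C@@H]3C(=[N+]4[C@H](C)CC[C@H]4C)[C@H]2C(=O)C[C@H]3C)cc1.[Cl-] | intermediate
13 | 7-[(4-methoxybenzyloxy)methyl]-4,7-dimethylbicyclo[3.1.1]heptane-2,6-dione | COc1ccc(COC[C@]2(C)[C@@H]3C(=O)[C@H]2C(=O)C[C@H]3C)cc1 | intermediate
14 | 7-(hydroxymethyl)-4,7-dimethylbicyclo[3.1.1]heptane-2,6-dione | OC[C@]1(C)[C@@H]2C(=O)[C@H]1C(=O)C[C@H]2C | intermediate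
15 | 4,7-dimethyl-2,6-dioxobicyclo[3.1.1]heptane-7-carbaldehyde | O=C[C@]1(C)[C@@H]2C(=O)[C@H]1C(=O)C[C@H]2C | intermediate
16 | 4,7-dimethyl-6-oxo-2-[(triisopropylsilyl)oxy]bicyclo[3.1.1]hept-2-ene-7-carbaldehyde | O=C[C@]1(C)[C@@H]2C(=O)[C@H]1C(O[Si](C(C)C)(C(C)C)C(C)C)=C[C@H]2C | intermediate
17 | 7-ethynyl-4,7-dimethyl-2-[(triisopropylsilyl)oxy]bicyclo[3.1.1]hept-2-en-6-one | C#C[C@]1(C)[C@@H]2C(=O)[C@H]1C(O[Si](C(C)C)(C(C)C)C(C)C)=C[C@H]2C | intermediate
18 | 2-methylpropanoyl chloride | CC(C)C(=O)Cl | starting material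
19 | 4,7-dimethyl-7-(4-methyl-3-oxopent-1-yn-1-yl)-2-[(triisopropylsilyl)oxy]bicyclo[3.1.1]hept-2-en-6-one | CC(C)C(=O)C#C[C@]1(C)[C@@H]2C(=O)[C@H]1C(O[Si](C(C)C)(C(C)C)C(C)C)=C[C@H]2C | intermediate
20 | 4,7-dimethyl-7-[(Z)-4-methyl-3-oxopent-1-en-1-yl]-2-[(triisopropylsilyl)oxy]bicyclo[3.1.1]hept-2-en-6-one | CC(C)C(=O)/C=C\[C@]1(C)[C@@H]2C(=O)[C@H]1C(O[Si](C(C)C)(C(C)C)C(C)C)=C[C@H]2C | intermediate
21 | lithium dienolate of 20 (C1–O–Li, C1=C11) | CC(C)=C([O-])/C=C\[C@]1(C)[C@@H]2C(=O)[C@H]1C(O[Si](C(C)C)(C(C)C)C(C)C)=C[C@H]2C.[Li+] | intermediate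
22 | lithium C6 alkoxide of the tricyclic aldol (C1 ketone, C2=C3, C8 TIPS enol ether) | O=C1C=C[C@]2(C)[C@@H]3[C@@]([O-])([C@H]2C(O[Si](C(C)C)(C(C)C)C(C)C)=C[C@H]3C)C1(C)C.[Li+] | intermediate
23 | C6 methyl oxalate of the tricyclic aldol | O=C1C=C[C@]2(C)[C@@H]3[C@@](OC(=O)C(=O)OC)([C@H]2C(O[Si](C(C)C)(C(C)C)C(C)C)=C[C@H]3C)C1(C)C | intermediate
24 | tricyclic enone with C6–H (C1 ketone, C2=C3, C8 TIPS enol ether) | O=C1C=C[C@]2(C)[C@@H]3[C@@H]([C@H]2C(O[Si](C(C)C)(C(C)C)C(C)C)=C[C@H]3C)C1(C)C | intermediate
25 | C1 allylic alcohol, C8 TIPS enol ether | O[C@@H]1C=C[C@]2(C)[C@@H]3[C@@H]([C@H]2C(O[Si](C(C)C)(C(C)C)C(C)C)=C[C@H]3C)C1(C)C | intermediate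
26 | C1 allylic alcohol, C8 ketone | O[C@@H]1C=C[C@]2(C)[C@@H]3[C@@H]([C@H]2C(=O)C[C@H]3C)C1(C)C | intermediate
27 | C1,C2,C3-triol, C8 ketone | O[C@@H]1[C@@H](O)[C@@H](O)[C@]2(C)[C@@H]3[C@@H]([C@H]2C(=O)C[C@H]3C)C1(C)C | intermediate
28 | C2,C3-acetonide, C1 alcohol, C8 ketone | O[C@@H]1[C@@H](OC(C)(C)O4)[C@@H]4[C@]2(C)[C@@H]3[C@@H]([C@H]2C(=O)C[C@H]3C)C1(C)C | intermediate
29 | angelic acid, (Z)-2-methylbut-2-enoic acid | C/C=C(/C)C(=O)O | starting material
30 | angelic 2,4,6-trichlorobenzoic anhydride | C/C=C(/C)C(=O)OC(=O)c1c(Cl)cc(Cl)cc1Cl | intermediate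
31 | C1 angelate, C2,C3-acetonide | C/C=C(/C)C(=O)O[C@@H]1[C@@H](OC(C)(C)O4)[C@@H]4[C@]2(C)[C@@H]3[C@@H]([C@H]2C(=O)C[C@H]3C)C1(C)C | intermediate
32 | C1 angelate, C2,C3-diol | C/C=C(/C)C(=O)O[C@@H]1[C@@H](O)[C@@H](O)[C@]2(C)[C@@H]3[C@@H]([C@H]2C(=O)C[C@H]3C)C1(C)C | intermediate
33 | (R)-2-methylbutanoic acid | CC[C@@H](C)C(=O)O | starting material
34 | (R)-2-methylbutanoic 2,4,6-trichlorobenzoic anhydride | CC[C@@H](C)C(=O)OC(=O)c1c(Cl)cc(Cl)cc1Cl | intermediate
35 | CNP0206299.1 | C/C=C(/C)C(=O)O[C@@H]1[C@@H](OC(=O)[C@H](C)CC)[C@@H](O)[C@]2(C)[C@@H]3[C@@H]([C@H]2C(=O)C[C@H]3C)C1(C)C | target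

**Step count**

Total steps: 20. Longest linear sequence: 20 steps (from 1 to 35).

**Steps most likely to fail**

Step 5 (proposed new method). What may go wrong: sluggish or misdirected acylation of the hindered enamine; attack on the face of the ether arm; passage through a boat, giving the C10 epimer; failure of the strained C7–C8 closure; retro-Claisen opening of the cyclobutanone during hydrolysis. The fallback is stepwise and uses known reactions, setting out from 8 and returning at 13. Stork Michael addition of 8 to diethyl ethylidenemalonate (MeCN, rt; then aqueous AcOH) should give diethyl 2-{1-[3-(4-methoxybenzyloxymethyl)-3-methyl-2-oxocyclobutyl]ethyl}malonate F1, under the same facial control by the amine. Krapcho dealkoxycarbonylation (LiCl, wet DMSO, 150 °C) gives the keto ethyl ester F2, where any C10 or C5 epimer is separated. LiOH gives the keto acid F3, and oxalyl chloride with catalytic DMF gives the keto acid chloride F4. Soft enolisation (MgBr2·OEt2, iPr2NEt, CH2Cl2) then closes C7–C8 by intramolecular C-acylation to 13.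

Step 12. What may go wrong: slow deprotonation of the hindered isopropyl ketone; an aldol equilibrium lying on the open side, so that the enolate and not the aldolate is acylated; Z→E isomerisation of the enone. The fallback sets out from 20 and returns at 23. Soft enolisation (TMSOTf, Et3N, CH2Cl2) gives the trimethylsilyl dienol ether F5. TiCl4 (CH2Cl2, −78 °C) then promotes an intramolecular Mukaiyama aldol addition, whose titanium aldolate does not revert and gives on work-up the free tertiary C6 alcohol F6. Acylation with methyl chlorooxoacetate (DMAP, pyridine) gives 23.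

Step 18. What may go wrong: slow acylation of the neopentyl C1 hydroxyl, and Z→E isomerisation of the angeloyl group at the temperature needed. The fallback sets out from 28 and returns at 31. DCC/DMAP esterification with 2-[bis(2,2,2-trifluoroethoxy)phosphoryl]propanoic acid, where forcing conditions do no harm, gives the C1 phosphonopropanoate F7 (mixture of epimers at the phosphonate carbon). Still–Gennari olefination (KHMDS, 18-crown-6, THF, −78 °C; acetaldehyde) then builds the (Z)-2-methylbut-2-enoate in place and gives 31.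

**Further compounds**

F1 | step 5 | diethyl 2-{1-[3-(4-methoxybenzyloxymethyl)-3-methyl-2-oxocyclobutyl]ethyl}malonate | COc1ccc(COC[C@]2(C)[C@@H]([C@H](C)C(C(=O)OCC)C(=O)OCC)C(=O)C2)cc1
F2 | step 5 | ethyl 3-[3-(4-methoxybenzyloxymethyl)-3-methyl-2-oxocyclobutyl]butanoate | COc1ccc(COC[C@]2(C)[C@@H]([C@H](C)CC(=O)OCC)C(=O)C2)cc1
F3 | step 5 | 3-[3-(4-methoxybenzyloxymethyl)-3-methyl-2-oxocyclobutyl]butanoic acid | COc1ccc(COC[C@]2(C)[C@@H]([C@H](C)CC(=O)O)C(=O)C2)cc1
F4 | step 5 | 3-[3-(4-methoxybenzyloxymethyl)-3-methyl-2-oxocyclobutyl]butanoyl chloride | COc1ccc(COC[C@]2(C)[C@@H]([C@H](C)CC(=O)Cl)C(=O)C2)cc1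
F5 | step 12 | trimethylsilyl dienol ether of 20 (C1–OSiMe3, C1=C11) | CC(C)=C(O[Si](C)(C)C)/C=C\[C@]1(C)[C@@H]2C(=O)[C@H]1C(O[Si](C(C)C)(C(C)C)C(C)C)=C[C@H]2C
F6 | step 12 | tricyclic aldol with free C6 hydroxyl (C1 ketone, C2=C3, C8 TIPS enol ether) | O=C1C=C[C@]2(C)[C@@H]3[C@@](O)([C@H]2C(O[Si](C(C)C)(C(C)C)C(C)C)=C[C@H]3C)C1(C)C
F7 | step 18 | C1 2-[bis(2,2,2-trifluoroethoxy)phosphoryl]propanoate of 28 | CC(C(=O)O[C@@H]1[C@@H](OC(C)(C)O4)[C@@H]4[C@]2(C)[C@@H]3[C@@H]([C@H]2C(=O)C[C@H]3C)C1(C)C)P(=O)(OCC(F)(F)F)OCC(F)(F)F
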